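**An impossible balance.** The gamma run cannot balance on the two species read: at 25.0 h that flask held 19.5% of the charge as starting material and 1.3% as target, so 79.2% of the charge stood in something nobody read.

| setting | gamma | eta | birch | ash | oak | larch |
|---|---|---|---|---|---|---|
| starting material | 0.050 M | 0.050 M | 0.050 M | 0.050 M | 0.050 M | 0.050 M |
| catalyst | 0.5 mol% | 2 mol% | 1 mol% | 1 mol% | 1 mol% | 1 mol% |
| temperature | −20 °C | 13 °C | −5 °C | 25 °C |  | −35 °C |
| remark | run made earlier | run made earlier |  |  | at −35 °C until 10 h, from then on at 25 °C |  |
| time |  |  | 15 h | 15 h | 15 h | 15 h |

| run | time / h | target / % | starting material / % |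
|---|---|---|---|
| gamma | 2.00 | 1.2 | 87.5 |
| gamma | 5.00 | 0.3 | 70.4 |
| gamma | 8.00 | 0 | 58.9 |
| gamma | 12.0 | 0 | 45.2 |
| gamma | 20.0 | 0 | 26.9 |
| gamma | 25.0 | 1.3 | 19.5 |
| eta | 0.417 | 0.5 | 80.2 |
| eta | 0.667 | 5.1 | 71.2 |
| eta | 1.00 | 5.2 | 62.2 |
| eta | 1.50 | 8.1 | 52.1 |
| eta | 3.00 | 8.9 | 37.5 |
| eta | 5.00 | 11.5 | 33.2 |

(readings scatter by 1 percentage point)

1. the flask that comes out highest in amount of target, in percent of the starting material charged, or "all alike" when all lie within 1.5 percentage points (birch / ash / oak / larch / all alike)
2. target at the end, in percent of the starting material charged, birch
3. target at the end, in percent of the starting material charged, ash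
4. target at the end, in percent of the starting material charged, oak
5. target at the end, in percent of the starting material charged, larch



**Stall in eta.** In the eta run the starting material fell more and more slowly, to 33.2% at the last reading, and my first thought was a dying catalyst. The objection was that a reverse step would stall the starting material in the same way, so I looked at the target. Between 3.00 h and 5.00 h the eta target took up 60.5% of what the starting material lost, more than the 16.9% of the first 1.50 h. That looked to me like a balance being approached, but the gain of 2.6 percentage points stands against a scatter of 1 point per reading, so I held this as a working belief.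

**Standing ratio.** On that belief I need not follow the large flow of starting material, and I treated the target as a small correction riding on it. The last eta reading gives 0.346 parts of target per part of starting material left. This standing ratio, target over starting material in a flask taken to have stopped moving, is what I carried on, an apparent equilibrium constant.

**Its limits.** Gamma objected first: the ratio times its last starting material gives 6.75%, more than the 1.3% read, so gamma did not stand at this ratio. I therefore set larch, colder than gamma, apart with little target, and birch, though warmer than gamma, with it as a guess. Ash stood warmer than eta from the start and oak stood so after 10 h, but oak had 5.00 h of warmth at half the eta loading, and I could not prove that this reaches standing. The ratio and the stall were also read at 13 °C, and I had no run warmer than eta to correct them. Taking over the last eta starting material as a guess, I still committed to about 11.5% for ash and for oak, which left those two unparted.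

**The comparison.** The forecast, reading eta as “catalyst dying”, named ash highest and gave 3% for birch, 5.5% for ash, 2.7% for oak and 0.2% for larch, with ash and oak below my figure.

**The result.** The highest flask was oak, at 16.1%, with ash at 10.1%, birch at 3.34% and larch at 0.259%. Ash ended with 100% of its catalyst.

    target ⇌ isomer of the product (K = 1.90, k = 0.00110 s⁻¹, Ea = 87.0 kJ mol⁻¹, ΔH = −54.0 kJ mol⁻¹)
    starting material + catalyst ⇌ target + catalyst, rate k2*[starting material]*[catalyst] forward; the back reaction follows from the equilibrium constant (K = 0.380, k = 0.0380 M⁻¹ s⁻¹, Ea = 52.0 kJ mol⁻¹, ΔH = 9.00 kJ mol⁻¹)
    starting material → uncatalysed product (k = 2.40 × 10⁻⁵ s⁻¹, Ea = 98.0 kJ mol⁻¹)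
    isomer of the product + catalyst ⇌ starting material + catalyst, rate k4*[catalyst]*[isomer of the product] forward; the back reaction follows from the equilibrium constant (k = 0.220 M⁻¹ s⁻¹, Ea = 55.0 kJ mol⁻¹)
    (constants at 25 °C)

The standing ratio times the 36.8% of starting material left in oak gives 12.7%, against the 16.1% found. In ash, with 23.2% left, it gives 8.03%, against the 10.1% found.

(The numbers in the tables were generated by integration with made-up constants; scatter was added.)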